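**Plan**

1. Numbering is that of eremophilane: ring A = C1–C5 and C10, ring B = C5–C10, C14 on C5, C15 on C4, isopropenyl C11–C13 on C7, ketone at C8, esters on O3 and O9. In the usual drawing (ring A left) both methyl groups, H10, the isopropenyl group and O9 are β and O3 is α (cis-decalin).
2. Retrosynthesis cuts the two ester C–O bonds, then the C9–O bond (α-hydroxylation of a C8=C9 silyl enol ether), then C6–C7 and C5–C10 together in an intramolecular Diels–Alder reaction, leaving an acyclic triene.
3. Enabling feature: ring B is a cyclohexanone (C8=O between C7 and C9), so its C8=C9 enol ether is the cyclohexene retron of a 2-silyloxydiene C7=C8–C9=C10 adding to C5=C6. O3 and C6 are 1,3-cis (both α) on ring A, so a one-carbon carbonyl bridge O3–C(=O)–C6 (a δ-lactone) can activate C5=C6, lock it Z and force the cis fusion; the bridge carbon is excised afterwards.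
4. Forward: Evans aldol (C3, C4) → unsaturated δ-lactone → chain extension to the silyloxytriene → cycloaddition closing rings A and B at once → lactone opening and decarboxylation at C6 → O3 tiglate → C9 hydroxylation → O9 senecioate → C7 epimerisation.
5. Stereochemistry: C3 and C4 come from the (S)-benzyloxazolidinone auxiliary. C5 and C10 are relayed from them through the tether and lactone in the cycloaddition. C9 comes from β-face epoxidation of the enol ether. C7 comes from equilibration to the all-equatorial ketone.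

Key step: step 9

Remark: C7 and C9 both flank the C8 ketone, and in the target every substituent on C3, C4, C7 and C9 can be equatorial in one cis-decalin conformer, so the natural configurations at C7 and C9 are taken to be the thermodynamic ones.

Step 1
Reactants: 1 (S)-4-benzyl-3-propanoyl-1,3-oxazolidin-2-one; 2 pent-4-enal
Product: 4 (S)-4-benzyl-3-[(2S,3R)-3-hydroxy-2-methylhept-6-enoyl]-1,3-oxazolidin-2-one, via boron Z-enolate 3 (not isolated)
Conditions: Bu2BOTf, Et3N, CH2Cl2, 0 °C; then 2, −78 → 0 °C; then H2O2, MeOH, pH 7 buffer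
Reagents that add atoms: none
Why: Evans syn-aldol reaction: the Z-boron enolate 3 adds to 2 through a chair Zimmerman–Traxler transition state on the face away from the benzyl group of the (S)-auxiliary, which sets the (2S,3R) syn pair that becomes C4 and C3 of the target.

Step 2
Reactants: 4 (S)-4-benzyl-3-[(2S,3R)-3-hydroxy-2-methylhept-6-enoyl]-1,3-oxazolidin-2-one
Product: 5 (2S,3R)-3-hydroxy-N-methoxy-N,2-dimethylhept-6-enamide
Conditions: MeNH(OMe)·HCl, AlMe3, CH2Cl2, −20 °C → rt
Reagents that add atoms: N,O-dimethylhydroxylamine hydrochloride, CNOC.Cl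
Why: Weinreb transamidation: the aluminium amide made from AlMe3 and the amine salt attacks the exocyclic imide carbonyl, activated by chelation with the free β-hydroxyl, and releases the auxiliary without touching either stereocenter.

Step 3
Reactants: 5 (2S,3R)-3-hydroxy-N-methoxy-N,2-dimethylhept-6-enamide
Product: 6 (3S,4R)-4-hydroxy-3-methyloct-7-en-2-one
Conditions: MeMgBr (3 equiv), THF, −20 → 0 °C
Reagents that add atoms: methylmagnesium bromide, C[Mg]Br
Why: Weinreb ketone synthesis: the chelated tetrahedral magnesium adduct survives until work-up, so a single methyl group (the future C14) is added and the α-stereocenter is not enolised at low temperature.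

Step 4
Reactants: 6 (3S,4R)-4-hydroxy-3-methyloct-7-en-2-one
Product: 8 (5R,6R)-6-(but-3-en-1-yl)-4,5-dimethyl-5,6-dihydro-2H-pyran-2-one, via ester ylide 7 (not isolated)
Conditions: Ph3P=C=C=O, PhMe, 110 °C
Reagents that add atoms: (triphenylphosphoranylidene)ketene (Bestmann ylide), O=C=C=P(c1ccccc1)(c1ccccc1)c1ccccc1
Why: Tandem acylation and intramolecular Wittig olefination with the Bestmann ylide: the hydroxyl adds to the ketene to give ester ylide 7, which condenses with the methyl ketone under neutral conditions to close the δ-lactone, the ring forcing the Z geometry of the trisubstituted C5=C6 alkene; no new stereocenter is formed.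

Step 5
Reactants: 8 (5R,6R)-6-(but-3-en-1-yl)-4,5-dimethyl-5,6-dihydro-2H-pyran-2-one; 9 (E)-but-2-enal
Product: 10 (E)-5-[(2R,3R)-3,4-dimethyl-6-oxo-3,6-dihydro-2H-pyran-2-yl]pent-2-enal
Conditions: 9 (5 equiv), second-generation Grubbs catalyst (5 mol %), CH2Cl2, 40 °C
Reagents that add atoms: none
Why: Olefin cross-metathesis: the monosubstituted alkene of 8 couples with the enal partner to give the E-enal with loss of propene, while the trisubstituted, electron-poor lactone alkene is inert to the catalyst.

Step 6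
Reactants: 10 (E)-5-[(2R,3R)-3,4-dimethyl-6-oxo-3,6-dihydro-2H-pyran-2-yl]pent-2-enal; 11 3-bromo-2-methylprop-1-ene
Product: 12 (5R,6R)-6-[(E)-5-hydroxy-7-methylocta-3,7-dien-1-yl]-4,5-dimethyl-5,6-dihydro-2H-pyran-2-one (both carbinol epimers)
Conditions: 11, In powder, THF/H2O (1:1), rt
Reagents that add atoms: none
Why: Barbier allylation: the methallylindium species formed in aqueous medium adds 1,2 to the aldehyde only, leaving the lactone untouched; the new carbinol centre forms as a mixture and is removed in step 7.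

Step 7
Reactants: 12 (5R,6R)-6-[(E)-5-hydroxy-7-methylocta-3,7-dien-1-yl]-4,5-dimethyl-5,6-dihydro-2H-pyran-2-one
Product: 13 (5R,6R)-4,5-dimethyl-6-[(E)-7-methyl-5-oxoocta-3,7-dien-1-yl]-5,6-dihydro-2H-pyran-2-one
Conditions: DMP, NaHCO3, CH2Cl2, 0 °C → rt
Reagents that add atoms: none
Why: Dess–Martin oxidation under buffered, non-basic conditions converts the allylic alcohol into the enone without moving the skipped C11=C12 double bond into conjugation.

Step 8
Reactants: 13 (5R,6R)-4,5-dimethyl-6-[(E)-7-methyl-5-oxoocta-3,7-dien-1-yl]-5,6-dihydro-2H-pyran-2-one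
Product: 14 (5R,6R)-4,5-dimethyl-6-[(3E,5Z)-7-methyl-5-(triisopropylsilyloxy)octa-3,5,7-trien-1-yl]-5,6-dihydro-2H-pyran-2-one
Conditions: TIPSOTf, Et3N, CH2Cl2, −78 → 0 °C
Reagents that add atoms: triisopropylsilyl trifluoromethanesulfonate, CC(C)[Si](OS(=O)(=O)C(F)(F)F)(C(C)C)C(C)C
Why: Soft enolisation with a silyl triflate and an amine: the ketone is silylated on oxygen and deprotonated at the doubly activated C7 methylene, which should give the Z enol ether with the isopropenyl group cis to the silyloxy group; the lactone is not enolised under these conditions.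

Step 9
Reactants: 14 (5R,6R)-4,5-dimethyl-6-[(3E,5Z)-7-methyl-5-(triisopropylsilyloxy)octa-3,5,7-trien-1-yl]-5,6-dihydro-2H-pyran-2-one
Product: 15 bridged tricyclic lactone: 3α-hydroxy-7α-isopropenyl-8-(triisopropylsilyloxy)-10βH-eremophila-8,11-diene-6α-carboxylic acid 6,3-lactone
Conditions: PhMe (0.01 M), BHT, Et3N (trace), sealed tube, 170 °C
Reagents that add atoms: none
Why: Thermal, concerted but asynchronous [4+2] cycloaddition (type 1 intramolecular Diels–Alder reaction) of the electron-rich 2-silyloxydiene C7=C8–C9=C10 onto the ester-activated C5=C6 bond of the unsaturated δ-lactone; the closest known reaction type is the intramolecular Diels–Alder reaction of 2-silyloxydienes with tethered unsaturated esters and lactones that creates angular methyl centres. Ring A closes as the six-membered tether ring through the C5–C10 bond (the C2–C1 chain reaches from the pseudo-axial C3 substituent across the lactone to its β-carbon, giving a 2-oxabicyclo[3.3.1]nonanone), and ring B closes as the new cyclohexene through the C6–C7 bond, leaving the C8=C9 silyl enol ether. C5 and C10: the tether can deliver the diene only to the lactone face that carries the C3 side chain, and only the transition state with the lactone carbonyl endo leads to a chair/chair bridged product, so the 5β-methyl/10β-H cis fusion follows from C3 and C4, the trans-fused alternative requiring a boat ring A. C6 and C7: suprafacial addition to the ring-locked Z dienophile places the carbonyl α on C6, and the Z enol ether (isopropenyl on the outside of the diene) places the isopropenyl group α on C7; C6 becomes CH2 in step 13 and C7 is corrected in step 16. The step needs periselectivity for the C7–C10 diene over the C8=C7–C11=C12 diene and a single regiochemistry, both secured by the two-carbon tether, which allows only a six-membered tether ring; the Z enol ether geometry also rules out 6π electrocyclisation of the triene, and conjugation with the isopropenyl group raises the HOMO coefficient at C10 so that the tether-imposed orientation is not electronically penalised.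

Step 10
Reactants: 15 bridged tricyclic lactone
Product: 16 allyl 3α-hydroxy-7α-isopropenyl-8-(triisopropylsilyloxy)-10βH-eremophila-8,11-diene-6α-carboxylate
Conditions: K2CO3 (0.2 equiv), allyl alcohol, rt
Reagents that add atoms: prop-2-en-1-ol, C=CCO
Why: Base-catalysed transesterification (lactone alcoholysis): allyloxide opens the bridged lactone, driven by loss of the 1,3-diaxial bridge on ring flip, which unmasks the 3α-hydroxyl and leaves C6 as an allyl ester; epimerisation at C6 would be without consequence because that centre is destroyed in step 13.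

Step 11
Reactants: 16 allyl 3α-hydroxy-7α-isopropenyl-8-(triisopropylsilyloxy)-10βH-eremophila-8,11-diene-6α-carboxylate; 17 (E)-2-methylbut-2-enoyl chloride
Product: 18 allyl 7α-isopropenyl-3α-[(E)-2-methylbut-2-enoyloxy]-8-(triisopropylsilyloxy)-10βH-eremophila-8,11-diene-6α-carboxylate
Conditions: 17, pyridine, DMAP (cat.), CH2Cl2, 0 °C → rt
Reagents that add atoms: none
Why: Acylation of the secondary C3 alcohol with the acid chloride under nucleophilic catalysis installs the tiglate with its E geometry intact; the silyl enol ether is stable to these non-acidic conditions.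

Step 12
Reactants: 18 allyl 7α-isopropenyl-3α-[(E)-2-methylbut-2-enoyloxy]-8-(triisopropylsilyloxy)-10βH-eremophila-8,11-diene-6α-carboxylate
Product: 19 7α-isopropenyl-3α-[(E)-2-methylbut-2-enoyloxy]-8-(triisopropylsilyloxy)-10βH-eremophila-8,11-diene-6α-carboxylic acid
Conditions: Pd(PPh3)4 (5 mol %), morpholine, THF, rt
Reagents that add atoms: none
Why: Tsuji–Trost-type deallylation: zerovalent palladium ionises only the allyl ester to a π-allyl complex that is captured by morpholine, freeing the hindered C6 acid without hydrolytic conditions that would endanger the tiglate or the enol ether.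

Step 13
Reactants: 19 7α-isopropenyl-3α-[(E)-2-methylbut-2-enoyloxy]-8-(triisopropylsilyloxy)-10βH-eremophila-8,11-diene-6α-carboxylic acid
Product: 21 7α-isopropenyl-8-(triisopropylsilyloxy)-10βH-eremophila-8,11-dien-3α-yl (E)-2-methylbut-2-enoate, via thiohydroxamate ester 20 (not isolated)
Conditions: 2-mercaptopyridine N-oxide, DCC, DMAP (cat.), CH2Cl2, dark, 0 °C → rt; then t-BuSH, hν (tungsten lamp), PhH, 15 °C
Reagents that add atoms: none
Why: Barton reductive decarboxylation: on irradiation ester 20 loses CO2 to give a secondary C6 radical, which should abstract hydrogen from t-BuSH faster than its reversible 3-exo closures onto the neighbouring π bonds can lead to rearrangement, so the activating carbon is excised and C6 becomes CH2.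

Step 14
Reactants: 21 7α-isopropenyl-8-(triisopropylsilyloxy)-10βH-eremophila-8,11-dien-3α-yl (E)-2-methylbut-2-enoate
Product: 23 9β-hydroxy-7α-isopropenyl-8-oxo-10βH-eremophil-11-en-3α-yl (E)-2-methylbut-2-enoate, via silyloxy epoxide 22 (not isolated)
Conditions: DMDO (1.05 equiv), acetone/CH2Cl2, −78 → −40 °C; then TBAF, AcOH, THF, 0 °C
Reagents that add atoms: dimethyldioxirane, CC1(C)OO1
Why: Rubottom oxidation: dimethyldioxirane epoxidises the electron-rich C8=C9 enol ether far faster than the isopropenyl or tiglate alkenes and from the β face, the α face being shielded by the pseudo-axial 7α-isopropenyl group and by C4 (axial on ring B), and fluoride-induced opening of 22 gives the C8 ketone with the 9β-hydroxyl (9R).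

Step 15
Reactants: 23 9β-hydroxy-7α-isopropenyl-8-oxo-10βH-eremophil-11-en-3α-yl (E)-2-methylbut-2-enoate; 24 3-methylbut-2-enoyl chloride
Product: 25 7α-isopropenyl-9β-(3-methylbut-2-enoyloxy)-8-oxo-10βH-eremophil-11-en-3α-yl (E)-2-methylbut-2-enoate
Conditions: 24, pyridine, DMAP (cat.), CH2Cl2, 0 °C
Reagents that add atoms: none
Why: Acylation of the α-hydroxy ketone with the acid chloride and pyridine, a base too weak to form the vinylketene that would deconjugate the senecioate, gives the 9β-ester with retention at C9.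

Step 16
Reactants: 25 7α-isopropenyl-9β-(3-methylbut-2-enoyloxy)-8-oxo-10βH-eremophil-11-en-3α-yl (E)-2-methylbut-2-enoate
Product: 26 (3R,4R,5R,7R,9R,10S)-9-(3-methylbut-2-enoyloxy)-8-oxo-10βH-eremophil-11-en-3-yl (E)-2-methylbut-2-enoate (7β-isopropenyl; the target)
Conditions: DBU (0.2 equiv), PhMe, 0 °C → rt
Reagents that add atoms: none
Why: Base-mediated epimerisation through the C8 enolate: C7 should equilibrate from the axial 7α-isopropenyl epimer (syn-axial to C4 in the cis-decalin) to the equatorial 7β epimer (7R), in which the substituents on C3, C4, C7 and C9 are all equatorial, and a catalytic amidine at low temperature is chosen to keep the C11=C12 bond out of conjugation.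

**Compound list**

1 | (S)-4-benzyl-3-propanoyl-1,3-oxazolidin-2-one | CCC(=O)N1C(=O)OC[C@@H]1Cc1ccccc1 | starting material
2 | pent-4-enal | C=CCCC=O | starting material
3 | (S)-4-benzyl-3-[(Z)-1-(dibutylboranyloxy)prop-1-enyl]-1,3-oxazolidin-2-one (not isolated) | C/C=C(\OB(CCCC)CCCC)N1C(=O)OC[C@@H]1Cc1ccccc1 | intermediate
4 | (S)-4-benzyl-3-[(2S,3R)-3-hydroxy-2-methylhept-6-enoyl]-1,3-oxazolidin-2-one | C=CCC[C@@H](O)[C@H](C)C(=O)N1C(=O)OC[C@@H]1Cc1ccccc1 | intermediate
5 | (2S,3R)-3-hydroxy-N-methoxy-N,2-dimethylhept-6-enamide | C=CCC[C@@H](O)[C@H](C)C(=O)N(C)OC | intermediate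
6 | (3S,4R)-4-hydroxy-3-methyloct-7-en-2-one | C=CCC[C@@H](O)[C@H](C)C(C)=O | intermediate
7 | (5R,6S)-6-methyl-7-oxooct-1-en-5-yl 2-(triphenyl-λ5-phosphanylidene)acetate (not isolated) | C=CCC[C@@H](OC(=O)C=P(c1ccccc1)(c1ccccc1)c1ccccc1)[C@H](C)C(C)=O | intermediate
8 | (5R,6R)-6-(but-3-en-1-yl)-4,5-dimethyl-5,6-dihydro-2H-pyran-2-one | C=CCC[C@H]1OC(=O)C=C(C)[C@H]1C | intermediate
9 | (E)-but-2-enal | C/C=C/C=O | starting material
10 | (E)-5-[(2R,3R)-3,4-dimethyl-6-oxo-3,6-dihydro-2H-pyran-2-yl]pent-2-enal | O=C/C=C/CC[C@H]1OC(=O)C=C(C)[C@H]1C | intermediate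
11 | 3-bromo-2-methylprop-1-ene | C=C(C)CBr | starting material
12 | (5R,6R)-6-[(E)-5-hydroxy-7-methylocta-3,7-dien-1-yl]-4,5-dimethyl-5,6-dihydro-2H-pyran-2-one (both carbinol epimers) | C=C(C)CC(O)/C=C/CC[C@H]1OC(=O)C=C(C)[C@H]1C | intermediate
13 | (5R,6R)-4,5-dimethyl-6-[(E)-7-methyl-5-oxoocta-3,7-dien-1-yl]-5,6-dihydro-2H-pyran-2-one | C=C(C)CC(=O)/C=C/CC[C@H]1OC(=O)C=C(C)[C@H]1C | intermediate
14 | (5R,6R)-4,5-dimethyl-6-[(3E,5Z)-7-methyl-5-(triisopropylsilyloxy)octa-3,5,7-trien-1-yl]-5,6-dihydro-2H-pyran-2-one | C=C(C)/C=C(O[Si](C(C)C)(C(C)C)C(C)C)/C=C/CC[C@H]1OC(=O)C=C(C)[C@H]1C | intermediate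
15 | 3α-hydroxy-7α-isopropenyl-8-(triisopropylsilyloxy)-10βH-eremophila-8,11-diene-6α-carboxylic acid 6,3-lactone (bridged tricycle; 4β,5β-dimethyl) | C=C(C)[C@@H]1[C@H]3[C@@]2(C)[C@H](CC[C@@H](OC3=O)[C@@H]2C)C=C1O[Si](C(C)C)(C(C)C)C(C)C | intermediate
16 | allyl 3α-hydroxy-7α-isopropenyl-8-(triisopropylsilyloxy)-10βH-eremophila-8,11-diene-6α-carboxylate | C=C(C)[C@@H]1[C@H](C(=O)OCC=C)[C@@]2(C)[C@H](CC[C@@H](O)[C@@H]2C)C=C1O[Si](C(C)C)(C(C)C)C(C)C | intermediate
17 | (E)-2-methylbut-2-enoyl chloride (tigloyl chloride) | C/C=C(\C)C(Cl)=O | starting material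
18 | allyl 7α-isopropenyl-3α-[(E)-2-methylbut-2-enoyloxy]-8-(triisopropylsilyloxy)-10βH-eremophila-8,11-diene-6α-carboxylate | C=C(C)[C@@H]1[C@H](C(=O)OCC=C)[C@@]2(C)[C@H](CC[C@@H](OC(=O)/C(C)=C/C)[C@@H]2C)C=C1O[Si](C(C)C)(C(C)C)C(C)C | intermediate
19 | 7α-isopropenyl-3α-[(E)-2-methylbut-2-enoyloxy]-8-(triisopropylsilyloxy)-10βH-eremophila-8,11-diene-6α-carboxylic acid | C=C(C)[C@@H]1[C@H](C(=O)O)[C@@]2(C)[C@H](CC[C@@H](OC(=O)/C(C)=C/C)[C@@H]2C)C=C1O[Si](C(C)C)(C(C)C)C(C)C | intermediate
20 | 2-thioxopyridin-1(2H)-yl ester of acid 19 (not isolated) | C=C(C)[C@@H]1[C@H](C(=O)ON3C=CC=CC3=S)[C@@]2(C)[C@H](CC[C@@H](OC(=O)/C(C)=C/C)[C@@H]2C)C=C1O[Si](C(C)C)(C(C)C)C(C)C | intermediate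
21 | 7α-isopropenyl-8-(triisopropylsilyloxy)-10βH-eremophila-8,11-dien-3α-yl (E)-2-methylbut-2-enoate | C=C(C)[C@@H]1C[C@@]2(C)[C@H](CC[C@@H](OC(=O)/C(C)=C/C)[C@@H]2C)C=C1O[Si](C(C)C)(C(C)C)C(C)C | intermediate
22 | 8β,9β-epoxy-7α-isopropenyl-8α-(triisopropylsilyloxy)-10βH-eremophil-11-en-3α-yl (E)-2-methylbut-2-enoate (not isolated) | C=C(C)[C@@H]1C[C@@]2(C)[C@H](CC[C@@H](OC(=O)/C(C)=C/C)[C@@H]2C)[C@H]3O[C@@]13O[Si](C(C)C)(C(C)C)C(C)C | intermediate
23 | 9β-hydroxy-7α-isopropenyl-8-oxo-10βH-eremophil-11-en-3α-yl (E)-2-methylbut-2-enoate | C=C(C)[C@@H]1C[C@@]2(C)[C@H](CC[C@@H](OC(=O)/C(C)=C/C)[C@@H]2C)[C@@H](O)C1=O | intermediate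
24 | 3-methylbut-2-enoyl chloride (senecioyl chloride) | CC(C)=CC(Cl)=O | starting material
25 | 7α-isopropenyl-9β-(3-methylbut-2-enoyloxy)-8-oxo-10βH-eremophil-11-en-3α-yl (E)-2-methylbut-2-enoate | C=C(C)[C@@H]1C[C@@]2(C)[C@H](CC[C@@H](OC(=O)/C(C)=C/C)[C@@H]2C)[C@@H](OC(=O)C=C(C)C)C1=O | intermediate
26 | (3R,4R,5R,7R,9R,10S)-9-(3-methylbut-2-enoyloxy)-8-oxo-10βH-eremophil-11-en-3-yl (E)-2-methylbut-2-enoate (3α-tigloyloxy, 9β-senecioyloxy, 7β-isopropenyl) | C=C(C)[C@H]1C[C@@]2(C)[C@H](CC[C@@H](OC(=O)/C(C)=C/C)[C@@H]2C)[C@@H](OC(=O)C=C(C)C)C1=O | target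

**Totals**

Total step count: 16. Longest linear sequence: 16 steps (1 → 26).

**Steps most likely to fail**

Step 9. The β-methyl lactone may be too weak a dienophile in the bridged transition state, so that desilylation, loss of enol ether geometry or oligomerisation of the silyloxytriene outpaces the cycloaddition. The fallback sets out from 14 and reverses the order of reduction and cycloaddition. Reduction with i-Bu2AlH (CH2Cl2, −78 °C) should give the lactol F1, whose ring-opened (Z)-hydroxy enal tautomer is a stronger, unbridged dienophile. Heating (PhMe, 120 °C) should then give the cis-fused hydroxy aldehyde F2; here allylic 1,3-strain between the C4–H bond and the Z formyl group, together with the endo formyl group, is expected to direct the same configurations at C5, C6, C7 and C10. Oxidation of the aldehyde (Ag2O, NaOH, aqueous EtOH) should give the hydroxy acid F3. O-Alkylation of its carboxylate (allyl bromide, Cs2CO3, DMF), which needs no acyl activation and so cannot relactonise, comes back to the route at 16.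

Step 13. Formation of the thiohydroxamate ester at the hindered C6 carboxyl group may be slow, and the C6 radical may rearrange by a homoallyl/cyclopropylcarbinyl 1,2-vinyl shift before hydrogen transfer. The fallback sets out from 15 and excises the carbon without radicals. Reduction with i-Bu2AlH (CH2Cl2, −78 °C) should give the lactol F4. Tsuji–Wilkinson decarbonylation of its open hydroxy aldehyde form with stoichiometric RhCl(PPh3)3 (xylene, 140 °C) should give the alcohol F5; competing hydroacylation of the neighbouring isopropenyl group is the weakness of this variant. Acylation of F5 with 17 (pyridine, DMAP, CH2Cl2) comes back to the route at 21.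

Step 16. Under base, migration of the C11=C12 double bond into conjugation with the ketone, or enolisation towards C9 followed by a 1,2-acyl shift, may compete with simple epimerisation at C7. The fallback sets out from 21 and equilibrates C7 before any acyl group sits on O9. Epoxidation with DMDO to 22, followed by warming on silica to induce the 1,4-silyl shift, should give the α-silyloxy ketone F6. DBU (PhMe, rt) should then equilibrate C7 to the 7β epimer F7, with O9 blocked as a bulky silyl ether that cannot migrate. HF·pyridine (THF, 0 °C) should free the hydroxy ketone F8, and acylation with 24 (pyridine, DMAP, CH2Cl2, 0 °C) comes back to the route at 26.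

**Further compounds**

F1 | step 9 | (5R,6R)-4,5-dimethyl-6-[(3E,5Z)-7-methyl-5-(triisopropylsilyloxy)octa-3,5,7-trien-1-yl]-5,6-dihydro-2H-pyran-2-ol (both anomers) | C=C(C)/C=C(O[Si](C(C)C)(C(C)C)C(C)C)/C=C/CC[C@H]1OC(O)C=C(C)[C@H]1C
F2 | step 9 | 3α-hydroxy-7α-isopropenyl-8-(triisopropylsilyloxy)-10βH-eremophila-8,11-diene-6α-carbaldehyde | C=C(C)[C@@H]1[C@H](C=O)[C@@]2(C)[C@H](CC[C@@H](O)[C@@H]2C)C=C1O[Si](C(C)C)(C(C)C)C(C)C
F3 | step 9 | 3α-hydroxy-7α-isopropenyl-8-(triisopropylsilyloxy)-10βH-eremophila-8,11-diene-6α-carboxylic acid | C=C(C)[C@@H]1[C@H](C(=O)O)[C@@]2(C)[C@H](CC[C@@H](O)[C@@H]2C)C=C1O[Si](C(C)C)(C(C)C)C(C)C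
F4 | step 13 | lactol of 15 (bridged hemiacetal between the C6 formyl carbon and O3; both anomers) | C=C(C)[C@@H]1[C@H]3[C@@]2(C)[C@H](CC[C@@H](OC3O)[C@@H]2C)C=C1O[Si](C(C)C)(C(C)C)C(C)C
F5 | step 13 | 7α-isopropenyl-8-(triisopropylsilyloxy)-10βH-eremophila-8,11-dien-3α-ol | C=C(C)[C@@H]1C[C@@]2(C)[C@H](CC[C@@H](O)[C@@H]2C)C=C1O[Si](C(C)C)(C(C)C)C(C)C
F6 | step 16 | 7α-isopropenyl-8-oxo-9β-(triisopropylsilyloxy)-10βH-eremophil-11-en-3α-yl (E)-2-methylbut-2-enoate | C=C(C)[C@@H]1C[C@@]2(C)[C@H](CC[C@@H](OC(=O)/C(C)=C/C)[C@@H]2C)[C@@H](O[Si](C(C)C)(C(C)C)C(C)C)C1=O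
F7 | step 16 | 7β-isopropenyl-8-oxo-9β-(triisopropylsilyloxy)-10βH-eremophil-11-en-3α-yl (E)-2-methylbut-2-enoate | C=C(C)[C@H]1C[C@@]2(C)[C@H](CC[C@@H](OC(=O)/C(C)=C/C)[C@@H]2C)[C@@H](O[Si](C(C)C)(C(C)C)C(C)C)C1=O
F8 | step 16 | 9β-hydroxy-7β-isopropenyl-8-oxo-10βH-eremophil-11-en-3α-yl (E)-2-methylbut-2-enoate | C=C(C)[C@H]1C[C@@]2(C)[C@H](CC[C@@H](OC(=O)/C(C)=C/C)[C@@H]2C)[C@@H](O)C1=O
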